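The easy thing comes first: the fed solution swells larch by a quarter of its starting volume.

| flask | substrate | coupling partner | time | remark |
|---|---|---|---|---|
| larch | 0.050 M | 1.20 equiv (fed, over 1.0 min) | 10 min | the fed solution adds 0.25 times the starting volume |
| cedar | 0.10 M | 1.20 equiv (fed, over 1.0 min) | 10 min | the fed solution adds 0.25 times the starting volume |
| alder | 0.20 M | 1.20 equiv (fed, over 1.0 min) | 10 min | the fed solution adds 0.25 times the starting volume |

    substrate + coupling partner ⇌ product (K1 = 8.13 /M, k1 = 0.593 /M/s)
    2 substrate → homo dimer (k2 = 0.754 /M/s)

- percentages count the substrate that a species holds: one homo dimer counts as two
- two of one species on the left: rate k times its square, two consumed each time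
- every charge counts on the volume at the start, and the solution that is fed holds the whole dose
- "hardly changes" means that all values lie within two and a half points (for a concentration: within two and a half percent of the largest)
- run time (larch): 10 min

- [product] at the end for larch, cedar, alder, in this order
- how that number moves from the first to the last of them (rises all the way / falls all the way / hardly changes / falls, then rises / rises, then falls)

**The hold.** If it stays free, the larch partner stands at 0.0480 M in the swollen volume, and I keep it there. The forward half-life of substrate by the coupling, 0.32 min with the whole larch charge present, is short against the 10 min run. So I treat the coupling as a pre-equilibrium: [product] is the equilibrium constant times [coupling partner][substrate]. Substrate and product together then form a pool that is larger than [substrate] by the hold factor, one plus that constant times [coupling partner], here 1.39.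

**The drain.** Dimer formation empties the pool, so the inverse of [substrate] climbs in a straight line. Its slope in larch is 1.08 /M/s, which is twice the dimer constant over the hold factor.

**The bracket.** For a ceiling I drop the starting term of that line. This gives 6.00 × 10⁻⁴ M in larch, and I call it the drain ceiling: [product] at most the equilibrium constant times [coupling partner] times the hold factor, over twice the dimer constant times the time. That ceiling is 1.25% of the [coupling partner] I held fixed. For a floor I suppose that the partner shelters nothing during the 1.0 min feed. The inverse of the larch pool then stands at 138 /M after dilution, and the line runs on from there, giving 5.02 × 10⁻⁴ M. Cedar has hold factor 1.78 and lies between 0.00115 M and 0.00154 M. Alder has 2.56 and lies between 0.00250 M and 0.00442 M. Each floor stands higher than the ceiling before it, so I expect a steady rise.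

**The forecast.** The forecast gives 5.300 × 10⁻⁴ M, 0.0013 M and 0.0033 M, rises all the way, on the ground that “the irreversible homo-dimerisation keeps draining free substrate”, and its larch value lies inside my bracket.

**The flasks.** The simulation gives 5.43 × 10⁻⁴ M, 0.00133 M and 0.00341 M, so the number rises all the way. In larch the relaxation half-life of the coupling, both ways together, is 0.113 min, much shorter than the 10 min run. Larch's 5.43 × 10⁻⁴ M stands below its drain ceiling of 6.00 × 10⁻⁴ M and above its floor. Alder's 0.00341 M stands below its drain ceiling of 0.00442 M and above its floor of 0.00250 M.

The numbers are made up; the result is computed.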